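**Retrosynthetic overview**

- Feature: in the cyclohexenone ring (C1 carbonyl, C2=C3 with ethyl on C3, C4 carbinol, C5–C6 oxirane, farnesyl on C6) the C1 ketone sits beside the oxygen-bearing quaternary C6. This is an α-ketol pattern in which both carbons can come from carbonyl carbons.
- Target 20 ⇒ C6 tertiary alcohol with a C5 mesylate (oxirane by anti closure, inversion at C5) ⇒ trans-acetonide α-ketol 15.
- 15 ⇒ (Z)-enal ketone 14 by carbene-catalysed crossed benzoin closure of the C1–C6 bond (C1 aldehyde as acyl anion, C6 farnesyl ketone as acceptor).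
- 14 ⇒ diol 13 (double oxidation) ⇒ aldehyde 9 plus farnesylbarium from 10; the (Z)-enoate comes from syn ethylcuprate addition to alkynoate 6; C3–C6 with both stereocentres come from D-threitol acetonide 1.
- Ring order: the dioxolane is carried in from 1 and later removed; the carbocycle C1–C6 closes in step 11; the oxirane closes in step 14.

Key step: step 11

The ring numbers C1–C6 defined above are used for the same atoms in every intermediate.

Assumption: the sense of induction of the triazolium catalyst on this substrate cannot be fixed in advance; the antipode that a test shows to be the matched partner of the trans-dioxolane is the one used.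

**Route**

Step 1
Reactants: 1 2,3-O-isopropylidene-D-threitol
Product: 2 mono-TBS ether of 1
Conditions: NaH (1.0 equiv), THF, 0 °C to rt; TBSCl (1.0 equiv)
Reagents that add atoms: tert-butyldimethylsilyl chloride CC(C)(C)[Si](C)(C)Cl
Why: O-silylation of the sparingly soluble monosodium alkoxide of the C2-symmetric diol should stop at the mono-ether, and no stereocentre is touched.

Step 2
Reactants: 2 mono-TBS ether
Product: 3 (4S,5R)-aldehyde (C3 aldehyde)
Conditions: (COCl)2, DMSO, CH2Cl2, −78 °C; Et3N, −78 to 0 °C
Reagents that add atoms: none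
Why: Swern oxidation of the primary alcohol should give the α-alkoxy aldehyde without epimerisation, since the trans-dioxolane is also the more stable epimer.

Step 3
Reactants: 3 aldehyde
Product: 4 1,1-dibromoalkene
Conditions: CBr4, PPh3, CH2Cl2, 0 °C
Reagents that add atoms: carbon tetrabromide BrC(Br)(Br)Br
Why: Ramirez dibromo-olefination (first stage of the Corey–Fuchs sequence) adds the future C2 to the aldehyde carbon C3 under non-basic conditions that leave silyl ether and acetonide intact.

Step 4
Reactants: 4 1,1-dibromoalkene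
Product: 6 methyl alkynoate, via lithium acetylide 5 (not isolated)
Conditions: n-BuLi (2.1 equiv), THF, −78 °C; ClCO2Me, −78 to 0 °C
Reagents that add atoms: methyl chloroformate COC(=O)Cl; n-butyllithium CCCC[Li] (lithium stays only in 5)
Why: The second stage of the Corey–Fuchs reaction (elimination, then bromine–lithium exchange) gives the lithium acetylide, which is C-acylated by the chloroformate to install C1 at the ester oxidation level.

Step 5
Reactants: 6 methyl alkynoate
Product: 7 (Z)-3-ethyl enoate
Conditions: EtMgBr (2 equiv per Cu), CuBr·SMe2, THF, −78 °C; MeOH then aq NH4Cl at −78 °C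
Reagents that add atoms: ethylmagnesium bromide CC[Mg]Br (ethyl group delivered as the cuprate)
Why: Syn carbocupration of the alkynoate puts ethyl on C3 and copper on C2 on the same side, and protonation with retention at −78 °C leaves the ester cis to C4, which is the (Z)-geometry that later brings C1 near C6.

Step 6
Reactants: 7 (Z)-enoate silyl ether
Product: 8 (Z)-enoate primary alcohol
Conditions: Bu4NF, AcOH, THF, 0 °C to rt
Reagents that add atoms: none
Why: Fluoride-mediated desilylation cleaves the Si–O bond, and the acetic acid buffer keeps the medium from deprotonating the γ-position of the (Z)-enoate or driving lactonisation.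

Step 7
Reactants: 8 primary alcohol
Product: 9 C6 aldehyde
Conditions: Dess–Martin periodinane, NaHCO3, CH2Cl2, 0 °C to rt
Reagents that add atoms: none
Why: Dess–Martin oxidation under buffered, non-basic conditions should give the α-alkoxy aldehyde without epimerising C5 or isomerising the (Z)-enoate; the aldehyde is used at once.

Step 8
Reactants: 9 C6 aldehyde; 10 (2E,6E)-farnesyl chloride
Product: 12 homoallylic alcohol (both C6 epimers), via farnesylbarium chloride 11 (not isolated)
Conditions: BaI2, lithium biphenylide (2 equiv), THF, rt; 10, −78 °C; then 9, −78 °C; aq NH4Cl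
Reagents that add atoms: barium diiodide [Ba+2].[I-].[I-] (barium stays only in 11)
Why: In this carbonyl allylation the allylic barium reagent, formed by oxidative insertion of activated barium into the C–Cl bond of 10, should add to the aldehyde through its unsubstituted α-terminus with retention of the (E)-alkene at −78 °C to give the linear farnesyl carbinol, the aldehyde reacting far faster than the hindered β,β-disubstituted enoate; the C6 configuration is irrelevant because C6 is oxidised in step 10.

Step 9
Reactants: 12 homoallylic alcohol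
Product: 13 (Z)-allylic alcohol / C6 alcohol diol
Conditions: i-Bu2AlH (excess), CH2Cl2, −78 to −40 °C; aq potassium sodium tartrate
Reagents that add atoms: none
Why: 1,2-Reduction of the conjugated ester by i-Bu2AlH (and of any lactone formed from 12) should give the (Z)-allylic alcohol with the trisubstituted alkenes and the acetonide untouched.

Step 10
Reactants: 13 diol
Product: 14 (Z)-enal farnesyl ketone
Conditions: Dess–Martin periodinane (excess), NaHCO3, CH2Cl2, 0 °C
Reagents that add atoms: none
Why: Double Dess–Martin oxidation reveals the (Z)-enal and the β,γ-unsaturated ketone together in one neutral operation, so neither sensitive carbonyl has to survive earlier steps; 14 is taken on without storage.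

Step 11
Reactants: 14 (Z)-enal farnesyl ketone
Product: 15 trans-acetonide α-ketol (6-hydroxy-6-farnesyl-3-ethylcyclohex-2-enone 4,5-acetonide)
Conditions: matched enantiomer of cis-2-(pentafluorophenyl)-5a,10b-dihydro-4H,6H-indeno[2,1-b][1,2,4]triazolo[4,3-d][1,4]oxazin-2-ium tetrafluoroborate (15 mol %), i-Pr2NEt (15 mol %), toluene (0.02 M), 0 to 23 °C
Reagents that add atoms: none
Why: Proposed new method: the triazolylidene adds to the C1 aldehyde of the (Z)-enal and proton transfer gives the conjugated enaminol (acyl anion equivalent), whose C1 attacks the α-alkoxy-activated C6 ketone while the enol proton passes to the developing alkoxide, and loss of the carbene leaves C1 as the enone carbonyl; the closest known reaction type is the carbene-catalysed intramolecular crossed aldehyde–ketone benzoin cyclisation to six-membered tertiary α-ketols, together with the use of enals as acyl-anion donors in Stetter reactions under electron-poor triazolium catalysis, whereas a (Z)-enal donor in such a benzoin closure is not established. The cyclohexenone ring C1–C6 closes in a 6-exo-trig mode onto the ketone carbonyl. The one new stereocentre, C6, is set by the matched pair of catalyst and trans-dioxolane: in the hydrogen-bonded transition state the ketone oxygen lies pseudo-equatorial beside the C1 oxygen, so the C6 hydroxyl should end trans to the C5 oxygen and cis to the C4 oxygen with the farnesyl group axial. The step needs acyl-anion reactivity at C1 in preference to homoenolate reactivity at C3 or redox loss of the C4 oxygen, and it needs ring closure to outrun base enolisation of the β,γ-unsaturated ketone and Z-to-E isomerisation of the enal. This is secured by the electron-poor N-pentafluorophenyl carbene, by the weak amine base in catalytic amount, by the (Z)-alkene and trans-dioxolane that hold C1 within bonding distance of C6, and by the fact that attack from C3 would need a four-membered ring.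

Step 12
Reactants: 15 trans-acetonide α-ketol
Product: 16 (4R,5S,6R)-triol
Conditions: AcOH–H2O–THF (4:1:1), 40 °C
Reagents that add atoms: none
Why: Acid-catalysed acetal hydrolysis is easy for the strained trans-fused dioxolane, so mild aqueous acetic acid should suffice and spare the tertiary α-ketol and the trisubstituted alkenes.

Step 13
Reactants: 16 triol
Product: 17 C4 TBS ether
Conditions: TBSCl, imidazole, DMF, 0 °C
Reagents that add atoms: tert-butyldimethylsilyl chloride CC(C)(C)[Si](C)(C)Cl
Why: Kinetic silylation should take the allylic C4 hydroxyl, because the C5 hydroxyl is flanked by the fully substituted C6 and the tertiary C6 hydroxyl is unreactive.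

Step 14
Reactants: 17 C4 TBS ether
Product: 19 TBS-protected epoxy enone, via C5 mesylate 18 (not isolated)
Conditions: MsCl, Et3N, CH2Cl2, 0 °C; then DBU, 0 °C to rt
Reagents that add atoms: methanesulfonyl chloride CS(=O)(=O)Cl (stays only in 18)
Why: Sulfonylation of the only free secondary hydroxyl is followed by intramolecular Williamson (3-exo-tet) closure, in which the C6 alkoxide displaces the anti C5 mesylate with inversion, placing the oxirane cis to the C4 oxygen; C6 has no hydrogen, so E1cB loss of the mesylate from the ketone side is not possible.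

Step 15
Reactants: 19 TBS-protected epoxy enone
Product: 20 CID44566894
Conditions: HF·pyridine, pyridine, THF, 0 °C to rt
Reagents that add atoms: none
Why: Buffered fluoride desilylation frees the C4 hydroxyl without base that could open or rearrange the epoxy ketone.

**Compound list**

1 | 2,3-O-isopropylidene-D-threitol, [(4R,5R)-2,2-dimethyl-1,3-dioxolane-4,5-diyl]dimethanol | OC[C@H]1OC(C)(C)O[C@@H]1CO | starting material
2 | [(4R,5R)-5-({[tert-butyl(dimethyl)silyl]oxy}methyl)-2,2-dimethyl-1,3-dioxolan-4-yl]methanol | OC[C@H]1OC(C)(C)O[C@@H]1CO[Si](C)(C)C(C)(C)C | intermediate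
3 | (4S,5R)-5-({[tert-butyl(dimethyl)silyl]oxy}methyl)-2,2-dimethyl-1,3-dioxolane-4-carbaldehyde | O=C[C@H]1OC(C)(C)O[C@@H]1CO[Si](C)(C)C(C)(C)C | intermediate
4 | tert-butyl{[(4R,5R)-5-(2,2-dibromoethenyl)-2,2-dimethyl-1,3-dioxolan-4-yl]methoxy}dimethylsilane | BrC(Br)=C[C@H]1OC(C)(C)O[C@@H]1CO[Si](C)(C)C(C)(C)C | intermediate
5 | lithium acetylide of the terminal alkyne derived from 4 (same dioxolane configuration) | [Li]C#C[C@H]1OC(C)(C)O[C@@H]1CO[Si](C)(C)C(C)(C)C | intermediate
6 | methyl 3-[(4R,5R)-5-({[tert-butyl(dimethyl)silyl]oxy}methyl)-2,2-dimethyl-1,3-dioxolan-4-yl]prop-2-ynoate | COC(=O)C#C[C@H]1OC(C)(C)O[C@@H]1CO[Si](C)(C)C(C)(C)C | intermediate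
7 | methyl (2Z)-3-[(4R,5R)-5-({[tert-butyl(dimethyl)silyl]oxy}methyl)-2,2-dimethyl-1,3-dioxolan-4-yl]pent-2-enoate | COC(=O)/C=C(CC)\[C@H]1OC(C)(C)O[C@@H]1CO[Si](C)(C)C(C)(C)C | intermediate
8 | methyl (2Z)-3-[(4R,5R)-5-(hydroxymethyl)-2,2-dimethyl-1,3-dioxolan-4-yl]pent-2-enoate | COC(=O)/C=C(CC)\[C@H]1OC(C)(C)O[C@@H]1CO | intermediate
9 | methyl (2Z)-3-[(4R,5S)-5-formyl-2,2-dimethyl-1,3-dioxolan-4-yl]pent-2-enoate | COC(=O)/C=C(CC)\[C@H]1OC(C)(C)O[C@@H]1C=O | intermediate
10 | (2E,6E)-farnesyl chloride | ClC/C=C(\C)CC/C=C(\C)CCC=C(C)C | starting material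
11 | (2E,6E)-farnesylbarium chloride | Cl[Ba]C/C=C(\C)CC/C=C(\C)CCC=C(C)C | intermediate
12 | methyl (2Z)-3-{(4R,5R)-5-[(3E,7E)-1-hydroxy-4,8,12-trimethyltrideca-3,7,11-trien-1-yl]-2,2-dimethyl-1,3-dioxolan-4-yl}pent-2-enoate (both carbinol epimers) | COC(=O)/C=C(CC)\[C@H]1OC(C)(C)O[C@@H]1C(O)C/C=C(\C)CC/C=C(\C)CCC=C(C)C | intermediate
13 | (2Z)-3-{(4R,5R)-5-[(3E,7E)-1-hydroxy-4,8,12-trimethyltrideca-3,7,11-trien-1-yl]-2,2-dimethyl-1,3-dioxolan-4-yl}pent-2-en-1-ol (both carbinol epimers) | OC/C=C(CC)\[C@H]1OC(C)(C)O[C@@H]1C(O)C/C=C(\C)CC/C=C(\C)CCC=C(C)C | intermediate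
14 | (2Z)-3-{(4R,5S)-2,2-dimethyl-5-[(3E,7E)-4,8,12-trimethyltrideca-3,7,11-trienoyl]-1,3-dioxolan-4-yl}pent-2-enal | O=C/C=C(CC)\[C@H]1OC(C)(C)O[C@@H]1C(=O)C/C=C(\C)CC/C=C(\C)CCC=C(C)C | intermediate
15 | (4R,5S,6R)-3-ethyl-6-hydroxy-4,5-(isopropylidenedioxy)-6-[(2E,6E)-3,7,11-trimethyldodeca-2,6,10-trien-1-yl]cyclohex-2-en-1-one (trans-fused acetonide; C6–OH cis to C4–O, trans to C5–O) | CCC1=CC(=O)[C@@](O)(C/C=C(\C)CC/C=C(\C)CCC=C(C)C)[C@H]2OC(C)(C)O[C@H]12 | intermediate
16 | (4R,5S,6R)-3-ethyl-4,5,6-trihydroxy-6-[(2E,6E)-3,7,11-trimethyldodeca-2,6,10-trien-1-yl]cyclohex-2-en-1-one | CCC1=CC(=O)[C@@](O)(C/C=C(\C)CC/C=C(\C)CCC=C(C)C)[C@@H](O)[C@@H]1O | intermediate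
17 | (4R,5S,6R)-4-{[tert-butyl(dimethyl)silyl]oxy}-3-ethyl-5,6-dihydroxy-6-[(2E,6E)-3,7,11-trimethyldodeca-2,6,10-trien-1-yl]cyclohex-2-en-1-one | CCC1=CC(=O)[C@@](O)(C/C=C(\C)CC/C=C(\C)CCC=C(C)C)[C@@H](O)[C@@H]1O[Si](C)(C)C(C)(C)C | intermediate
18 | C5 methanesulfonate of 17 (C4 OTBS, C5 OMs trans to the C6 OH) | CCC1=CC(=O)[C@@](O)(C/C=C(\C)CC/C=C(\C)CCC=C(C)C)[C@@H](OS(C)(=O)=O)[C@@H]1O[Si](C)(C)C(C)(C)C | intermediate
19 | (1R,5R,6R)-5-{[tert-butyl(dimethyl)silyl]oxy}-4-ethyl-1-[(2E,6E)-3,7,11-trimethyldodeca-2,6,10-trien-1-yl]-7-oxabicyclo[4.1.0]hept-3-en-2-one | CCC1=CC(=O)[C@]2(C/C=C(\C)CC/C=C(\C)CCC=C(C)C)O[C@@H]2[C@@H]1O[Si](C)(C)C(C)(C)C | intermediate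
20 | (1R,5R,6R)-4-ethyl-5-hydroxy-1-[(2E,6E)-3,7,11-trimethyldodeca-2,6,10-trien-1-yl]-7-oxabicyclo[4.1.0]hept-3-en-2-one (CID44566894) | CCC1=CC(=O)[C@]2(C/C=C(\C)CC/C=C(\C)CCC=C(C)C)O[C@@H]2[C@@H]1O | target

**Totals and risk**

Total step count: 15. Longest linear sequence: 15 steps (1 to 20); farnesyl chloride 10 enters at step 8.

Steps most likely to fail:

1. Step 11 (proposed new method). The carbene adduct of the enal may react through its homoenolate or redox manifold (protonation at C3, loss of the C4 oxygen) rather than at C1. The amine may enolise the β,γ-unsaturated ketone or isomerise the (Z)-enal before closure. The closure may also proceed with the wrong facial selectivity at C6. Fallback, from 14 back to 15: a reductive ketyl–carbonyl (pinacol-type) cyclisation with SmI2 (THF, t-BuOH, −78 °C) forms the same C1–C6 bond and should give the cis-1,2-diol with the new C6 oxygen trans to the neighbouring C5 oxygen, the acetonide-protected ring diol F1. Oxidation of its secondary allylic C1 hydroxyl with MnO2 (CH2Cl2, rt) then gives 15.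

2. Step 8. The allylic barium reagent may lose α-regioselectivity or (E)-geometry if metalation is incomplete or the mixture warms, and it may attack the enoate. Fallback, from 9 and 10 back to 13: 10 and sodium benzenesulfinate (DMF, rt) give (2E,6E)-farnesyl phenyl sulfone F2. Its α-lithio derivative (n-BuLi, THF, −78 °C) adds to 9 through the sulfonyl-bearing carbon to give β-hydroxy sulfone F3. Dess–Martin oxidation gives β-keto sulfone F4. SmI2 (THF–MeOH, −78 °C) removes the sulfonyl group to give keto ester F5. Excess i-Bu2AlH then reduces ketone and ester together to diol 13.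

3. Step 13. Site selectivity between the two secondary hydroxyls may be poor, with silylation at C5 or at both positions. Fallback, from 16 directly to 20: phenylboronic acid (toluene, MgSO4, rt) bridges the cis-1,3 hydroxyls at C4 and C6 as the six-membered cyclic phenylboronate F6, leaving only the C5 hydroxyl free. MsCl and Et3N (CH2Cl2, 0 °C) give boronate mesylate F7. K2CO3 in MeOH–H2O (0 °C) cleaves the boronate, and the more acidic α-ketol hydroxyl at C6 should ionise first, so that its alkoxide closes the oxirane with inversion at C5 to give 20.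

**Further compounds**

F1 | step 11 | C1 carbinol of 15: 3-ethyl-4,5-(isopropylidenedioxy)-6-farnesylcyclohex-2-ene-1,6-diol (C4, C5, C6 as in 15; C1 epimers) | CCC1=CC(O)[C@@](O)(C/C=C(\C)CC/C=C(\C)CCC=C(C)C)[C@H]2OC(C)(C)O[C@H]12
F2 | step 8 | (2E,6E)-farnesyl phenyl sulfone | O=S(=O)(C/C=C(\C)CC/C=C(\C)CCC=C(C)C)c1ccccc1
F3 | step 8 | β-hydroxy sulfone from 9 and lithiated F2 (carbinol and sulfonyl carbons as epimer mixtures) | COC(=O)/C=C(CC)\[C@H]1OC(C)(C)O[C@@H]1C(O)C(/C=C(\C)CC/C=C(\C)CCC=C(C)C)S(=O)(=O)c1ccccc1
F4 | step 8 | β-keto sulfone | COC(=O)/C=C(CC)\[C@H]1OC(C)(C)O[C@@H]1C(=O)C(/C=C(\C)CC/C=C(\C)CCC=C(C)C)S(=O)(=O)c1ccccc1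
F5 | step 8 | methyl (2Z)-3-{(4R,5S)-2,2-dimethyl-5-[(3E,7E)-4,8,12-trimethyltrideca-3,7,11-trienoyl]-1,3-dioxolan-4-yl}pent-2-enoate | COC(=O)/C=C(CC)\[C@H]1OC(C)(C)O[C@@H]1C(=O)C/C=C(\C)CC/C=C(\C)CCC=C(C)C
F6 | step 13 | cyclic phenylboronate of 16 across the C4 and C6 oxygens (C5 hydroxyl free) | CCC1=CC(=O)[C@]2(C/C=C(\C)CC/C=C(\C)CCC=C(C)C)OB(c3ccccc3)O[C@H]1[C@@H]2O
F7 | step 13 | C5 methanesulfonate of F6 | CCC1=CC(=O)[C@]2(C/C=C(\C)CC/C=C(\C)CCC=C(C)C)OB(c3ccccc3)O[C@H]1[C@@H]2OS(C)(=O)=O
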